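The coupling partner is the charge I follow in the red flask, the one asked about. The blue run, made earlier, carries more of it and otherwise the same charges.

in all of them: substrate 0.50 M; temperature 0 °C

| charge | coupling partner | second reagent | capture agent | remark | time |
|---|---|---|---|---|---|
| red | 0.25 M | 0.60 M | 0.50 M | the very flask that is asked about, followed so far |  |
| blue | 0.38 M | 0.60 M | 0.50 M | run made earlier |  |
| flask | 0.250 M | 0.600 M | 0.500 M |  | 4.0 h |

red run (percent of the substrate charged): time / h: target / % = 0.667: 35.6; 1.33: 32.5; 2.00: 34.7; 2.50: 33.5; 3.00: 35.2; 4.00: 34.8

blue run (percent of the substrate charged): time / min: target / % = 6.00: 15.2; 15.0: 36.6; 30.0: 47.8; 50.0: 50.2; 60.0: 52.6; 80.0: 49.6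

(scatter of a reading: 1 percentage point)

* target, in percent of the substrate first charged, at 4.0 h
* the remedy with the largest gain of target, or "none" below 2 percentage points (south-west / west / north-west / north-east / none)
* target present, in percent of the substrate first charged, after west
* target present, in percent of the substrate first charged, after north-west

- south-west: at 4.0 h raise the temperature by 20 K, then wait 4.0 h
- west: at 4.0 h add substrate, 50.0% of the amount charged, then wait 4.0 h
- north-west: change nothing and wait 4.0 h more
- north-east: at 4.0 h add coupling partner, 50.0% of the amount charged, then wait 4.0 h

- what is added takes up no volume worth counting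
- a reading or a percentage of target counts all its forms, free or not
- the earlier runs do not show what temperature does; that part of a forecast is a guess

Both runs go flat. Red averages 34.4%, and blue holds about 50.8% from 50.0 min. Those plateaus stand in the ratio 1.48 and the partner charges in the ratio 1.52, while the substrate charges are equal, so I take the coupling partner as the limiting reagent. From blue I read the partner share 66.8%, the target at the plateau divided by the coupling partner consumed, mole for mole, and I take the charge as consumed once a run stands flat. Carried to the red flask, it gives 33.4%, near what red reads, and the two come from different runs.

Now I turn the settings one by one. Waiting first: red reads 35.6% at 0.667 h and 34.8% at 4.00 h, a difference inside the scatter, so I expect no gain. Extra substrate brings no partner, so target should stay at 34.4%. Extra partner is another matter, since the share turns it into a gain of 17 percentage points. Temperature is a guess, and with the plateau reached I guess no gain.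

The forecast puts target at 34.4% now, 34.4% after west and 34.4% after north-west, and chooses north-east, reasoning that “the yield tracks the partner”. It counts roughly 15 points for that remedy, where I count 17 points.

The red flask stands at 34.1%, and after west and north-west at 34.1% and 34.1%. The gains are 0 points for west, 0 points for north-west, 0 points for south-west and 16 points for north-east, where the share gave 17 points.

    substrate + coupling partner → open intermediate (k = 0.0120 M⁻¹ s⁻¹, Ea = 50.0 kJ mol⁻¹)
    second reagent + open intermediate → target (k = 0.00320 M⁻¹ s⁻¹, Ea = 55.0 kJ mol⁻¹)
    crystals ⇌ target, rate k3*(cs3 - [target]) while solid is left; crystals form when [target] > cs3 (solubility = 0.190 M, k = 0.0150 s⁻¹)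
    open intermediate + capture agent → trapped intermediate (k = 7.50 × 10⁻⁴ M⁻¹ s⁻¹, Ea = 53.0 kJ mol⁻¹)
    open intermediate → decomposed reagent (k = 4.00 × 10⁻⁴ s⁻¹, Ea = 80.0 kJ mol⁻¹)
    (constants at 0 °C)

At 0.0376 h the making of target uses open intermediate 4.7 times as fast as its loss to decomposed reagent. The half-lives of open intermediate by its losses, each taken alone, are 0.51 h to the capture agent, with the other concentrations as charged, and 0.48 h to decomposed reagent. The neighbour flask with 1.0 M of coupling partner keeps 50.0% of that charge at 4.00 h, with substrate at 0%; the share, applied to the partner consumed there, gives 66.8% of the substrate charged, and that flask holds 64.3%, crystals counted.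

All runs are calculated with made-up constants, noise included.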